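Numbering: chain C1H2=C2(CH3)–C3H(OH)–C4H2–C5H2–C6(=CH2)–, ring C7(OH)–C8H2–C9H2–C10(CH3)(Br)–C11H(Cl)–C12H2.
Enabling feature: the isopropenyl carbinol C1=C2(CH3)–C3H(OH) is an isomerised 2,2-dimethyloxirane. Once ring C7–C12 is saturated and halogenated, the prenyl alkene C2=C3 is the only trisubstituted alkene left, so a chiral electrophilic oxidant can address it alone.
Cuts, in retrosynthetic order: C2–O/C1–H isomerisation back to the C2–C3 oxirane; the oxirane C2–O and C3–O bonds; C6=CH2; C5–C6; C10–Br; C11–Cl; the C10–C11 epoxide oxygen; the Diels–Alder bonds C7–C12 and C8–C9.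
Forward order: the cyclohexene ring C7–C12 is closed first from isoprene, then oxidised and halogenated at the amide stage. The C1–C5 chain is then joined as a Grignard reagent, C6 is methylenated, and the oxirane is closed and reopened last.
Stereochemistry: C7 comes from the acetal centre of an (R)-lactic acid dioxolanone. C10 and C11 are relayed from C7–OH by directed epoxidation, anti opening by chloride and retentive bromination. C3 comes from the D-fructose-derived ketone alone.

Key step: step 12

Remark: both chiral controllers are taken to induce in their established sense, that is, diene attack anti to the tert-butyl group of the dioxolanone and the (R)-oxirane from a prenyl terminus with the D-fructose-derived ketone.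

Step 1
Reactants: 1 (R)-lactic acid; 2 pivalaldehyde (2,2-dimethylpropanal)
Product: 3 (2R,5R)-2-tert-butyl-5-methyl-1,3-dioxolan-4-one
Conditions: p-TsOH·H2O (cat), pentane, reflux, Dean–Stark trap; crystallisation from pentane–Et2O, −78 °C
Reagents that add atoms: none
Why: Acid-catalysed acetalisation under thermodynamic control favours the cis-2,5-disubstituted dioxolanone, so the lactic acid centre fixes the new acetal centre C2 as (R), and cold crystallisation should remove the trans isomer.

Step 2
Reactants: 3 (2R,5R)-2-tert-butyl-5-methyl-1,3-dioxolan-4-one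
Product: 4 (2S,5S)-5-bromo-2-tert-butyl-5-methyl-1,3-dioxolan-4-one (Br trans to tert-butyl; the C2 descriptor changes by priority only)
Conditions: NBS, AIBN (cat), cyclohexane, reflux
Reagents that add atoms: N-bromosuccinimide, O=C1CCC(=O)N1Br
Why: Wohl–Ziegler-type radical bromination takes the captodatively activated C5–H and delivers bromine to the planar radical on the face away from the tert-butyl group, a centre that is erased in the next step.

Step 3
Reactants: 4 (2S,5S)-5-bromo-2-tert-butyl-5-methyl-1,3-dioxolan-4-one
Product: 5 (2R)-2-tert-butyl-5-methylidene-1,3-dioxolan-4-one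
Conditions: Et3N, Et2O, 0 °C to rt
Reagents that add atoms: none
Why: E2 dehydrobromination of the tertiary α-bromo lactone removes a methyl proton and gives the exocyclic alkene, while the acetal centre, now the only stereocentre, is untouched.

Step 4
Reactants: 5 (2R)-2-tert-butyl-5-methylidene-1,3-dioxolan-4-one; 6 isoprene
Product: 7 (2R,5S)-2-tert-butyl-8-methyl-1,3-dioxaspiro[4.5]dec-7-en-4-one
Conditions: isoprene (excess), 2,6-di-tert-butyl-4-methylphenol (trace), toluene, sealed tube, 110 °C
Reagents that add atoms: none
Why: In this thermal Diels–Alder reaction of a 2-oxyacrylate-type dienophile, isoprene adds to the exocyclic alkene from the face opposite the tert-butyl group, which sets C7 as (S), and the large HOMO coefficient at C1 of isoprene pairs with the methylene carbon of 5 to give the para orientation, the minor meta isomer being removed by chromatography.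

Step 5
Reactants: 7 (2R,5S)-2-tert-butyl-8-methyl-1,3-dioxaspiro[4.5]dec-7-en-4-one
Product: 8 (1S)-1-hydroxy-N-methoxy-N,4-dimethylcyclohex-3-ene-1-carboxamide
Conditions: MeNH(OMe)·HCl, i-PrMgCl, THF, −20 to 0 °C; aq NH4Cl
Reagents that add atoms: N,O-dimethylhydroxylamine hydrochloride, CNOC.Cl
Why: Aminolysis of the activated acetal-lactone by the magnesium amide (Weinreb amide formation) opens the dioxolanone at the acyl carbon and releases the auxiliary aldehyde on work-up, which frees C7–OH without touching the C7 centre.

Step 6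
Reactants: 8 (1S)-1-hydroxy-N-methoxy-N,4-dimethylcyclohex-3-ene-1-carboxamide
Product: 9 (1S,3S,6R)-3-hydroxy-N-methoxy-N,6-dimethyl-7-oxabicyclo[4.1.0]heptane-3-carboxamide (oxirane oxygen cis to C7–OH)
Conditions: VO(acac)2 (cat), t-BuOOH, CH2Cl2, 0 °C to rt
Reagents that add atoms: tert-butyl hydroperoxide, CC(C)(C)OO
Why: In this hydroxyl-directed epoxidation of a homoallylic cyclohexenol, the vanadium alkoxide formed at the pseudoaxial C7–OH carries the peroxide to the alkene face syn to that oxygen, which sets C10 (R) and C11 (S), a course established for 1-methylcyclohexen-4-ols such as terpinen-4-ol.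

Step 7
Reactants: 9 (1S,3S,6R)-3-hydroxy-N-methoxy-N,6-dimethyl-7-oxabicyclo[4.1.0]heptane-3-carboxamide
Product: 10 (1S,3R,4R)-3-chloro-1,4-dihydroxy-N-methoxy-N,4-dimethylcyclohexane-1-carboxamide
Conditions: LiCl, AcOH, THF, rt
Reagents that add atoms: lithium chloride, [Li+].[Cl-]
Why: Halide opening of an epoxide under nucleophilic, only weakly acidic conditions is an SN2 process that goes to the secondary carbon C11 from the face opposite the oxirane oxygen, so C11 is inverted to (R) with Cl trans to both hydroxyl groups and the C10–O bond stays intact.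

Step 8
Reactants: 10 (1S,3R,4R)-3-chloro-1,4-dihydroxy-N-methoxy-N,4-dimethylcyclohexane-1-carboxamide
Product: 11 (1S,3R,4R)-4-bromo-3-chloro-1-hydroxy-N-methoxy-N,4-dimethylcyclohexane-1-carboxamide
Conditions: anhydrous HBr, CH2Cl2, −20 to 0 °C
Reagents that add atoms: hydrogen bromide, Br
Why: In this SN1 conversion of a tertiary alcohol to a tertiary bromide with neighbouring-halogen participation, only C10–OH can ionise because the C7 carbinol is geminal to the amide carbonyl, ionisation runs from the chair in which C10–O is axial and antiperiplanar to C11–Cl, and the chlorine-bridged cation should take up bromide on the face that water left, so C10 keeps its configuration and Br stands trans to Cl.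

Step 9
Reactants: 12 5-bromo-2-methylpent-2-ene
Product: 13 (4-methylpent-3-en-1-yl)magnesium bromide
Conditions: Mg turnings, I2 (trace), THF, 25–40 °C
Reagents that add atoms: magnesium, [Mg]
Why: Grignard formation from a primary homoallylic bromide is routine, and the remote trisubstituted alkene does not interfere.

Step 10
Reactants: 11 (1S,3R,4R)-4-bromo-3-chloro-1-hydroxy-N-methoxy-N,4-dimethylcyclohexane-1-carboxamide; 13 (4-methylpent-3-en-1-yl)magnesium bromide
Product: 14 1-[(1S,3R,4R)-4-bromo-3-chloro-1-hydroxy-4-methylcyclohexyl]-5-methylhex-4-en-1-one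
Conditions: 13 (3.5 equiv), THF, −20 to 0 °C; aq NH4Cl
Reagents that add atoms: none
Why: In this Weinreb ketone synthesis, the first equivalent deprotonates C7–OH, the reagent then adds once to the N-methoxy-N-methylamide, and the magnesium chelate holds the tetrahedral adduct until work-up, so the C5–C6 bond forms without over-addition while the diequatorial bromochloride offers no antiperiplanar pair for halophilic attack.

Step 11
Reactants: 14 1-[(1S,3R,4R)-4-bromo-3-chloro-1-hydroxy-4-methylcyclohexyl]-5-methylhex-4-en-1-one
Product: 16 (1S,3R,4R)-4-bromo-3-chloro-4-methyl-1-(6-methylhepta-1,5-dien-2-yl)cyclohexan-1-ol, via β-hydroxysilane 15 (not isolated)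
Conditions: Me3SiCH2Li, CeCl3 (3 equiv each), THF, −78 to −20 °C; aq NH4Cl; then 48% aq HF, MeCN, 0 °C
Reagents that add atoms: (trimethylsilyl)methyllithium, [Li]C[Si](C)(C)C
Why: In this Peterson methylenation in its organocerium form, the weakly basic reagent adds to the hindered, enolisable ketone without touching the halides, and acid-induced anti elimination of the silyl and hydroxyl groups of 15 gives the C6 methylene group and erases the transient C6 centre.

Step 12
Reactants: 16 (1S,3R,4R)-4-bromo-3-chloro-4-methyl-1-(6-methylhepta-1,5-dien-2-yl)cyclohexan-1-ol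
Product: 17 (1S,3R,4R)-4-bromo-3-chloro-1-{4-[(2R)-3,3-dimethyloxiran-2-yl]but-1-en-2-yl}-4-methylcyclohexan-1-ol
Conditions: 1,2:4,5-di-O-isopropylidene-β-D-erythro-2,3-hexodiulo-2,6-pyranose (30 mol %), KHSO5 (as 2KHSO5·KHSO4·K2SO4, 1.4 equiv), K2CO3, Bu4NHSO4 (cat), MeCN–CH2(OMe)2/aq Na2B4O7 buffer, pH about 10.5, −10 to 0 °C
Reagents that add atoms: potassium peroxymonosulfate, [K+].[O-]S(=O)(=O)OO
Why: KHSO5 adds to the carbonyl group of the fructose-derived ketone and closes to a chiral dioxirane, which hands one oxygen atom to C2=C3 in a single concerted step through a spiro transition state and regenerates the ketone (Shi asymmetric epoxidation, the closest known reaction type and one established for prenyl termini). The only ring that closes is the oxirane O–C2–C3, formed by suprafacial [2+1] oxygen-atom transfer in which both C–O bonds are made on the same alkene face. C3 is the only new stereocentre and is set by the catalyst alone: in the favoured spiro arrangement the C4 chain points away from the fused dioxolane of the ketone, so the D-fructose series gives the (R)-oxirane, and the nearest substrate stereocentre C7 is too remote to matter. The step needs site selectivity between C2=C3 and C6=CH2; the electrophilic dioxirane prefers the more electron-rich trisubstituted alkene, 1,1-disubstituted alkenes are poor substrates for this ketone, and C6=CH2 is further shielded by the quaternary C7, so a small excess of oxidant at or below 0 °C should stop at the mono-epoxide. The ring no longer holds an alkene, and solvolysis of its tertiary bromide in the buffered aqueous medium is slowed by the inductive pull of the vicinal chlorine.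

Step 13
Reactants: 17 (1S,3R,4R)-4-bromo-3-chloro-1-{4-[(2R)-3,3-dimethyloxiran-2-yl]but-1-en-2-yl}-4-methylcyclohexan-1-ol
Product: 18 (1S,3R,4R)-4-bromo-3-chloro-1-[(5R)-5-hydroxy-6-methylhepta-1,6-dien-2-yl]-4-methylcyclohexan-1-ol (target)
Conditions: Et2Al(TMP) (4 equiv; from 2,2,6,6-tetramethylpiperidine, n-BuLi, Et2AlCl), toluene, 0 °C; aqueous work-up
Reagents that add atoms: none
Why: In this epoxide to allylic alcohol isomerisation with an aluminium amide, aluminium binds the oxirane oxygen (one equivalent is spent on C7–OH), the hindered amide removes a syn proton from a methyl group on C2 through a cyclic transition state as the more substituted C2–O bond breaks, and the C3–O bond passes with its (R) configuration into 18.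

Compound list
1 | (R)-lactic acid | C[C@@H](O)C(=O)O | starting material
2 | pivalaldehyde | CC(C)(C)C=O | starting material
3 | (2R,5R)-2-tert-butyl-5-methyl-1,3-dioxolan-4-one | O=C1O[C@H](C(C)(C)C)O[C@@H]1C | intermediate
4 | (2S,5S)-5-bromo-2-tert-butyl-5-methyl-1,3-dioxolan-4-one | O=C1O[C@H](C(C)(C)C)O[C@]1(Br)C | intermediate
5 | (2R)-2-tert-butyl-5-methylidene-1,3-dioxolan-4-one | O=C1O[C@H](C(C)(C)C)OC1=C | intermediate
6 | isoprene | C=CC(C)=C | starting material
7 | (2R,5S)-2-tert-butyl-8-methyl-1,3-dioxaspiro[4.5]dec-7-en-4-one | O=C1O[C@H](C(C)(C)C)O[C@]12CCC(C)=CC2 | intermediate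
8 | (1S)-1-hydroxy-N-methoxy-N,4-dimethylcyclohex-3-ene-1-carboxamide | CON(C)C(=O)[C@]1(O)CCC(C)=CC1 | intermediate
9 | (1S,3S,6R)-3-hydroxy-N-methoxy-N,6-dimethyl-7-oxabicyclo[4.1.0]heptane-3-carboxamide | CON(C)C(=O)[C@]1(O)CC[C@@]2(C)O[C@H]2C1 | intermediate
10 | (1S,3R,4R)-3-chloro-1,4-dihydroxy-N-methoxy-N,4-dimethylcyclohexane-1-carboxamide | CON(C)C(=O)[C@]1(O)CC[C@@](C)(O)[C@H](Cl)C1 | intermediate
11 | (1S,3R,4R)-4-bromo-3-chloro-1-hydroxy-N-methoxy-N,4-dimethylcyclohexane-1-carboxamide | CON(C)C(=O)[C@]1(O)CC[C@@](C)(Br)[C@H](Cl)C1 | intermediate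
12 | 5-bromo-2-methylpent-2-ene | CC(C)=CCCBr | starting material
13 | (4-methylpent-3-en-1-yl)magnesium bromide | CC(C)=CCC[Mg]Br | intermediate
14 | 1-[(1S,3R,4R)-4-bromo-3-chloro-1-hydroxy-4-methylcyclohexyl]-5-methylhex-4-en-1-one | CC(C)=CCCC(=O)[C@]1(O)CC[C@@](C)(Br)[C@H](Cl)C1 | intermediate
15 | (1S,3R,4R)-4-bromo-3-chloro-1-[2-hydroxy-6-methyl-1-(trimethylsilyl)hept-5-en-2-yl]-4-methylcyclohexan-1-ol (either configuration at the silyl carbinol carbon) | CC(C)=CCCC(O)(C[Si](C)(C)C)[C@]1(O)CC[C@@](C)(Br)[C@H](Cl)C1 | intermediate
16 | (1S,3R,4R)-4-bromo-3-chloro-4-methyl-1-(6-methylhepta-1,5-dien-2-yl)cyclohexan-1-ol | CC(C)=CCCC(=C)[C@]1(O)CC[C@@](C)(Br)[C@H](Cl)C1 | intermediate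
17 | (1S,3R,4R)-4-bromo-3-chloro-1-{4-[(2R)-3,3-dimethyloxiran-2-yl]but-1-en-2-yl}-4-methylcyclohexan-1-ol | CC1(C)O[C@@H]1CCC(=C)[C@]1(O)CC[C@@](C)(Br)[C@H](Cl)C1 | intermediate
18 | (1S,3R,4R)-4-bromo-3-chloro-1-[(5R)-5-hydroxy-6-methylhepta-1,6-dien-2-yl]-4-methylcyclohexan-1-ol | C=C(C)[C@H](O)CCC(=C)[C@]1(O)CC[C@@](C)(Br)[C@H](Cl)C1 | target

Total step count: 13. Longest linear sequence: 12 (steps 1–8 and 10–13).

**Steps most likely to fail**

**Step 8.**
- Chlorine bridging in the C10 cation may be too weak, so that bromide is taken up from the other face after ring relaxation.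
- The cation may also lose a proton.
- It may be trapped across the ring by the C7 hydroxyl or the amide oxygen.
- The fallback sets out from 9 and comes back at 11. It makes the C10–Br bond through a radical instead of a cation.
- Epoxide 9 is isomerised with Et2Al(TMP) in toluene to the exocyclic allylic alcohol (1S,3S)-1,3-dihydroxy-N-methoxy-N-methyl-4-methylidenecyclohexane-1-carboxamide F1.
- An Appel reaction (PPh3, CCl4) exchanges the secondary allylic C11 hydroxyl for chloride with inversion and gives (1S,3R)-3-chloro-1-hydroxy-N-methoxy-N-methyl-4-methylidenecyclohexane-1-carboxamide F2.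
- Markovnikov hydrobromination by hydrogen-atom transfer (Co(acac)2, t-BuOOH, Et3SiH, TsBr) then places H on the methylidene carbon and Br on C10.
- The tertiary β-chloro radical is expected to accept bromine anti to the C–Cl bond that eclipses its singly occupied orbital, which leads to 11.

**Step 7.**
- Chloride may attack the tertiary carbon C10. The hydrogen-bonded half-chair with axial C7–OH opens diaxially at C10 (Fürst–Plattner rule), whereas diaxial opening at C11 needs the amide group axial and syn to the incoming chloride.
- Acid-induced closure of a C7–O–C10 ether is a second drain.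
- The fallback sets out from 8 and comes back at 10. It replaces the epoxide by a cis-fused cyclic sulfate, in which C11–O is axial in the chair with equatorial amide, so SN2 displacement at C11 needs no ring flip and no acid.
- Hydrogen-bond-directed dihydroxylation of 8 (OsO4, TMEDA, CH2Cl2, −78 °C, then aq Na2SO3) gives (1S,3S,4R)-1,3,4-trihydroxy-N-methoxy-N,4-dimethylcyclohexane-1-carboxamide F3.
- SOCl2 and Et3N close the O3,O4-cyclic sulfite of this triol F4.
- NaIO4 with catalytic RuCl3 oxidises it to the O3,O4-cyclic sulfate F5.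
- LiCl in DMF opens the sulfate at C11 with inversion to lithium (1R,2R,4S)-2-chloro-4-hydroxy-4-[methoxy(methyl)carbamoyl]-1-methylcyclohexyl sulfate F6.
- Catalytic H2SO4 in wet THF cleaves the sulfate ester at sulfur and gives 10.

**Step 13.**
- The aluminium amide may remove HBr across C10.
- The Lewis-acidic aluminium may abstract halide.
- Proton removal may occur at C4 in place of a methyl group.
- The fallback sets out from 17 and comes back at 18. It avoids base altogether.
- Benzeneselenol with catalytic ZnI2 in CH2Cl2 opens the oxirane at its tertiary carbon C2, the carbon that best carries positive charge. The C3–O bond stays untouched, and the product is (1S,3R,4R)-4-bromo-3-chloro-1-[(5R)-5-hydroxy-6-methyl-6-(phenylselanyl)hept-1-en-2-yl]-4-methylcyclohexan-1-ol F7.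
- H2O2 in THF at 0 °C oxidises it to (1S,3R,4R)-4-bromo-3-chloro-1-[(5R)-5-hydroxy-6-methyl-6-(phenylseleninyl)hept-1-en-2-yl]-4-methylcyclohexan-1-ol F8.
- F8 undergoes selenoxide syn elimination at or below room temperature, away from the carbinol carbon and towards a methyl group, to give 18.

Further compounds
F1 | step 8 | (1S,3S)-1,3-dihydroxy-N-methoxy-N-methyl-4-methylidenecyclohexane-1-carboxamide | CON(C)C(=O)[C@]1(O)CCC(=C)[C@@H](O)C1
F2 | step 8 | (1S,3R)-3-chloro-1-hydroxy-N-methoxy-N-methyl-4-methylidenecyclohexane-1-carboxamide | CON(C)C(=O)[C@]1(O)CCC(=C)[C@H](Cl)C1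
F3 | step 7 | (1S,3S,4R)-1,3,4-trihydroxy-N-methoxy-N,4-dimethylcyclohexane-1-carboxamide | CON(C)C(=O)[C@]1(O)CC[C@@](C)(O)[C@@H](O)C1
F4 | step 7 | O3,O4-cyclic sulfite of F3 (either configuration at sulfur) | CON(C)C(=O)[C@]1(O)CC[C@@]2(C)OS(=O)O[C@H]2C1
F5 | step 7 | O3,O4-cyclic sulfate of F3 | CON(C)C(=O)[C@]1(O)CC[C@@]2(C)OS(=O)(=O)O[C@H]2C1
F6 | step 7 | lithium (1R,2R,4S)-2-chloro-4-hydroxy-4-[methoxy(methyl)carbamoyl]-1-methylcyclohexyl sulfate | [Li+].CON(C)C(=O)[C@]1(O)CC[C@@](C)(OS(=O)(=O)[O-])[C@H](Cl)C1
F7 | step 13 | (1S,3R,4R)-4-bromo-3-chloro-1-[(5R)-5-hydroxy-6-methyl-6-(phenylselanyl)hept-1-en-2-yl]-4-methylcyclohexan-1-ol | CC(C)([Se]c1ccccc1)[C@H](O)CCC(=C)[C@]1(O)CC[C@@](C)(Br)[C@H](Cl)C1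
F8 | step 13 | (1S,3R,4R)-4-bromo-3-chloro-1-[(5R)-5-hydroxy-6-methyl-6-(phenylseleninyl)hept-1-en-2-yl]-4-methylcyclohexan-1-ol | CC(C)([Se](=O)c1ccccc1)[C@H](O)CCC(=C)[C@]1(O)CC[C@@](C)(Br)[C@H](Cl)C1
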